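Everything rests on opening both rings F at C2'–C3' and C5'–C6'. Each C5(E)–C1'(F) axis, crowded by four ortho oxygens, then enters as an sp3 carbon–aryl bond and not through biaryl coupling. The feature used: ring F carries free hydroxyls on C2', C4' and C6', the pattern of a cyclised triketide, and is symmetric about that axis. In one operation a bis(arylmalonate) takes up two molecules of dimethyl 3-oxopentanedioate, giving four C–C bonds and both aromatic rings F. The precursor is ring D (1-benzyloxy, 4-methoxy) holding two trimethoxylated rings E, each with CH(CO2Me)2 on C5. Rings A, B, B' and C follow as one aryl bromide.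

Key step: step 6

**Ring labels**
- A is the terminal 3,5-dihydroxyphenoxy ring.
- B carries A–O on C1, OH on C2 and C6, C–O on C4, and ring B' on C5.
- C carries B–O on C1, OH on C2 and C6, and D–O on C4.
- D carries C–O on C1, E–O on C2 and C6, and OH on C4.
- E (twice) is bound through O1 to D and through C5 to C1' of F (twice).

**Stereochemistry:** the target has no stereocentre. None of its three biaryl axes is stereogenic, because B' and both rings F are symmetric about them.

**Design notes**
- Ring D enters as a 2,6-difluorobenzaldehyde. Its O1 and O4 therefore differ from the first step, and no oxidising quinone meets an electron-rich phenol.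
- Bromine is placed on rings E only after etherification, when no free p-methoxyphenol is present.
- The benzylated dibromide is the branch point for both the malonate route and a cross-coupling fallback.

**Assumption:** every compound marked as starting material in the list is taken as a catalogue chemical.

## Route

Step 1
Reactants: 1 2,4,6-trimethoxyphenol (2.2 equiv); 2 2,6-difluoro-4-methoxybenzaldehyde
Product: 3 4-methoxy-2,6-bis(2,4,6-trimethoxyphenoxy)benzaldehyde
Conditions: K2CO3, DMSO, 110 °C, N2
Reagents that add atoms: none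
Why: Twofold SNAr in which both fluorines lie ortho to the formyl group that stabilises the Meisenheimer adducts, while the C4 methoxy group is meta to the reacting carbons and does not feed electrons into them.

Step 2
Reactants: 3 4-methoxy-2,6-bis(2,4,6-trimethoxyphenoxy)benzaldehyde
Product: 4 2,6-bis(3-bromo-2,4,6-trimethoxyphenoxy)-4-methoxybenzaldehyde
Conditions: NBS (2.05 equiv), dry MeCN, 0 °C to rt
Reagents that add atoms: N-bromosuccinimide, O=C1CCC(=O)N1Br
Why: Electrophilic aromatic bromination, where the two equivalent CH positions of each ring E (ortho, ortho and para to three methoxy groups) are far more nucleophilic than those of the formyl-bearing ring D and the first bromine deactivates its own ring, so one bromine per ring E should enter at the future C5.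

Step 3
Reactants: 4 2,6-bis(3-bromo-2,4,6-trimethoxyphenoxy)-4-methoxybenzaldehyde
Product: 6 2,6-bis(3-bromo-2,4,6-trimethoxyphenoxy)-4-methoxyphenol, via aryl formate 5 (not isolated)
Conditions: mCPBA, CH2Cl2, 0 °C to rt; NaHCO3 wash; crude formate: K2CO3 (cat.), MeOH, rt
Reagents that add atoms: 3-chloroperoxybenzoic acid, OOC(=O)c1cccc(Cl)c1
Why: Baeyer–Villiger oxidation in which the 2,4,6-trioxygenated aryl group migrates in preference to hydride, and mild methanolysis of the formate frees O1 of ring D as the only phenol.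

Step 4
Reactants: 6 2,6-bis(3-bromo-2,4,6-trimethoxyphenoxy)-4-methoxyphenol
Product: 7 2-benzyloxy-1,3-bis(3-bromo-2,4,6-trimethoxyphenoxy)-5-methoxybenzene
Conditions: BnBr, K2CO3, DMF, 50 °C
Reagents that add atoms: benzyl bromide, BrCc1ccccc1
Why: Williamson etherification of the single phenol with a group that withstands palladium catalysis, alkoxide, saponification and methylation and can later be removed beside methyl ethers.

Step 5
Reactants: 7 2-benzyloxy-1,3-bis(3-bromo-2,4,6-trimethoxyphenoxy)-5-methoxybenzene; 8 dimethyl malonate (4 equiv)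
Product: 9 2-benzyloxy-5-methoxy-1,3-bis{3-[bis(methoxycarbonyl)methyl]-2,4,6-trimethoxyphenoxy}benzene
Conditions: Pd(dba)2 (10 mol%), P(t-Bu)3·HBF4 (20 mol%), K3PO4, toluene, 90 °C
Reagents that add atoms: none
Why: Palladium-catalysed enolate α-arylation (Buchwald–Hartwig type), where the bulky electron-rich phosphine lets zerovalent palladium insert into the electron-rich, doubly ortho-substituted bromides and speeds reductive elimination, and the hindered product enolate cannot be arylated again.

Step 6
Reactants: 9 2-benzyloxy-5-methoxy-1,3-bis{3-[bis(methoxycarbonyl)methyl]-2,4,6-trimethoxyphenoxy}benzene; 10 dimethyl 3-oxopentanedioate (3 equiv)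
Product: 12 2-benzyloxy-5-methoxy-1,3-bis{3-[2,4,6-trihydroxy-3,5-bis(methoxycarbonyl)phenyl]-2,4,6-trimethoxyphenoxy}benzene, via open-chain bis-Claisen adduct 11 (not isolated)
Conditions: NaOMe premixed 1:1 with 10 (3 equiv, slow addition), toluene–MeOH, 110 °C, MeOH distilled off; then 1 M HCl
Reagents that add atoms: none
Why: Proposed new method: the sodium enolate of 10 C-acylates one ester group of a still protonated arylmalonate (intermolecular Claisen condensation, C2'–C3'), and in the resulting open-chain arm of 11 the second α-carbon C5' attacks the remaining malonate ester C6', after which loss of methanol and enolisation give the aromatic trihydroxyisophthalate. The closest known reaction type is the alkoxide-mediated condensation of simple dialkyl malonates with acetonedicarboxylates to phloroglucinol dicarboxylates, which has not been shown for arylmalonates bearing two ortho oxygens. Each of the two rings F closes in a 6-exo-trig Dieckmann-type acylation, with C1' supplied by the malonate methine, so the axis with four ortho oxygens exists before the ring does. No stereocentre is created, and the new axes are not stereogenic because ring F is symmetric about C1'–C4'. The step needs C- over O-closure and cross- over self-condensation: a pyranone from O-closure is reopened by methoxide while the aromatic phenoxide is the thermodynamic sink, 10 is the more acidic partner so that base matched to it leaves the malonate electrophilic, and slow addition keeps free 10 scarce. Regiochemistry is degenerate because 10 and each malonate are symmetric, and methyl esters matched with methoxide exclude ester scrambling.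

Step 7
Reactants: 12 2-benzyloxy-5-methoxy-1,3-bis{3-[2,4,6-trihydroxy-3,5-bis(methoxycarbonyl)phenyl]-2,4,6-trimethoxyphenoxy}benzene
Product: 14 2-benzyloxy-5-methoxy-1,3-bis[2,4,6-trimethoxy-3-(2,4,6-trihydroxyphenyl)phenoxy]benzene, via tetracarboxylic acid 13 (not isolated)
Conditions: 2 M NaOH, MeOH, reflux, Ar; then HCl to pH 1, 60 °C
Reagents that add atoms: none
Why: Saponification followed by protodecarboxylation, since 2,4,6-trihydroxybenzoic acids lose CO2 readily by ipso protonation through their keto tautomers, while methyl and benzyl ethers are untouched.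

Step 8
Reactants: 14 2-benzyloxy-5-methoxy-1,3-bis[2,4,6-trimethoxy-3-(2,4,6-trihydroxyphenyl)phenoxy]benzene
Product: 15 2-benzyloxy-5-methoxy-1,3-bis[2,4,6-trimethoxy-3-(2,4,6-trimethoxyphenyl)phenoxy]benzene
Conditions: Me2SO4 (excess), K2CO3, acetone, reflux, Ar
Reagents that add atoms: dimethyl sulfate, COS(=O)(=O)OC
Why: Williamson-type O-methylation with a hard electrophile and a weak base, the standard way to favour O- over C-alkylation of phloroglucinols, caps all six hydroxyls so that only O1 of ring D can be unmasked next.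

Step 9
Reactants: 15 2-benzyloxy-5-methoxy-1,3-bis[2,4,6-trimethoxy-3-(2,4,6-trimethoxyphenyl)phenoxy]benzene
Product: 16 4-methoxy-2,6-bis[2,4,6-trimethoxy-3-(2,4,6-trimethoxyphenyl)phenoxy]phenol
Conditions: H2 (1 atm), Pd/C, EtOAc–MeOH, rt
Reagents that add atoms: none
Why: Catalytic hydrogenolysis cleaves the single benzyl aryl ether, whereas methyl ethers, diaryl ethers and biaryl bonds are inert.

Step 10
Reactants: 17 4-fluoro-2,6-dimethoxybenzaldehyde
Product: 18 3-bromo-4-fluoro-2,6-dimethoxybenzaldehyde
Conditions: NBS (1.0 equiv), MeCN, rt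
Reagents that add atoms: N-bromosuccinimide, O=C1CCC(=O)N1Br
Why: Electrophilic aromatic bromination at one of the two equivalent positions that are ortho and para to the methoxy groups and meta to the formyl group, held at the monobromide by stoichiometry.

Step 11
Reactants: 18 3-bromo-4-fluoro-2,6-dimethoxybenzaldehyde; 19 (2,4,6-trimethoxyphenyl)boronic acid (2 equiv)
Product: 20 4-fluoro-2,6-dimethoxy-3-(2,4,6-trimethoxyphenyl)benzaldehyde
Conditions: Pd(OAc)2 (5 mol%), SPhos (10 mol%), K3PO4, toluene–H2O, 100 °C
Reagents that add atoms: none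
Why: Suzuki–Miyaura coupling with a dialkylbiarylphosphine, a system established for biaryls with three or four ortho substituents (one of them here only fluorine), with excess 19 offsetting protodeboronation.

Step 12
Reactants: 20 4-fluoro-2,6-dimethoxy-3-(2,4,6-trimethoxyphenyl)benzaldehyde; 21 4-bromo-2,6-dimethoxyphenol
Product: 22 4-(4-bromo-2,6-dimethoxyphenoxy)-2,6-dimethoxy-3-(2,4,6-trimethoxyphenyl)benzaldehyde
Conditions: Cs2CO3, DMSO, 130 °C, N2
Reagents that add atoms: none
Why: SNAr at the fluorine para to the formyl group, done on small molecules where forcing conditions are affordable, while the bromine on the electron-rich ring C has no activation and stays.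

Step 13
Reactants: 22 4-(4-bromo-2,6-dimethoxyphenoxy)-2,6-dimethoxy-3-(2,4,6-trimethoxyphenyl)benzaldehyde
Product: 24 4-(4-bromo-2,6-dimethoxyphenoxy)-2,6-dimethoxy-3-(2,4,6-trimethoxyphenyl)phenol, via aryl formate 23 (not isolated)
Conditions: mCPBA, CH2Cl2, 0 °C to rt; NaHCO3 wash; crude formate: K2CO3 (cat.), MeOH, rt
Reagents that add atoms: 3-chloroperoxybenzoic acid, OOC(=O)c1cccc(Cl)c1
Why: Baeyer–Villiger oxidation with migration of the trioxygenated ring B, followed by methanolysis, turns the spent activating group into O1 of ring B.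

Step 14
Reactants: 24 4-(4-bromo-2,6-dimethoxyphenoxy)-2,6-dimethoxy-3-(2,4,6-trimethoxyphenyl)phenol; 25 (3,5-dimethoxyphenyl)boronic acid (2 equiv)
Product: 26 1-(4-bromo-2,6-dimethoxyphenoxy)-4-(3,5-dimethoxyphenoxy)-3,5-dimethoxy-2-(2,4,6-trimethoxyphenyl)benzene
Conditions: Cu(OAc)2 (2 equiv), pyridine, 4 Å MS, CH2Cl2, rt, drying tube
Reagents that add atoms: none
Why: Chan–Lam coupling, which tolerates phenols with two ortho substituents when the boronic acid is unhindered and runs at room temperature, so the aryl bromide is not touched.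

Step 15
Reactants: 16 4-methoxy-2,6-bis[2,4,6-trimethoxy-3-(2,4,6-trimethoxyphenyl)phenoxy]phenol; 26 1-(4-bromo-2,6-dimethoxyphenoxy)-4-(3,5-dimethoxyphenoxy)-3,5-dimethoxy-2-(2,4,6-trimethoxyphenyl)benzene
Product: 27 docosa-O-methyl ether of the target
Conditions: CuI (20 mol%), picolinic acid (40 mol%), K3PO4, DMSO, 100 °C, Ar
Reagents that add atoms: none
Why: Ullmann-type diaryl ether synthesis in which the bromine-bearing C4 of ring C has only hydrogen neighbours, so all crowding lies on the phenoxide partner, the case this ligand system is known to tolerate.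

Step 16
Reactants: 27 docosa-O-methyl ether of the target
Product: 28 CNP0117322.0
Conditions: BBr3 (about 3 equiv per OMe), CH2Cl2, −78 °C to rt, Ar; then ice-water
Reagents that add atoms: none
Why: Lewis-acid ether cleavage in which BBr3 binds each methoxy oxygen and bromide removes the methyl group by SN2, whereas the five diaryl ether and three biaryl bonds offer no sp3 carbon, so hydrolysis of the aryl borates should free all 22 hydroxyls.

## Compound list

1 | 2,4,6-trimethoxyphenol | COc1cc(OC)c(O)c(OC)c1 | starting material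
2 | 2,6-difluoro-4-methoxybenzaldehyde | COc1cc(F)c(C=O)c(F)c1 | starting material
3 | 4-methoxy-2,6-bis(2,4,6-trimethoxyphenoxy)benzaldehyde | COc1cc(Oc2c(OC)cc(OC)cc2OC)c(C=O)c(Oc2c(OC)cc(OC)cc2OC)c1 | intermediate
4 | 2,6-bis(3-bromo-2,4,6-trimethoxyphenoxy)-4-methoxybenzaldehyde | COc1cc(Oc2c(OC)cc(OC)c(Br)c2OC)c(C=O)c(Oc2c(OC)cc(OC)c(Br)c2OC)c1 | intermediate
5 | 2,6-bis(3-bromo-2,4,6-trimethoxyphenoxy)-4-methoxyphenyl formate (not isolated) | COc1cc(Oc2c(OC)cc(OC)c(Br)c2OC)c(OC=O)c(Oc2c(OC)cc(OC)c(Br)c2OC)c1 | intermediate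
6 | 2,6-bis(3-bromo-2,4,6-trimethoxyphenoxy)-4-methoxyphenol | COc1cc(Oc2c(OC)cc(OC)c(Br)c2OC)c(O)c(Oc2c(OC)cc(OC)c(Br)c2OC)c1 | intermediate
7 | 2-benzyloxy-1,3-bis(3-bromo-2,4,6-trimethoxyphenoxy)-5-methoxybenzene | COc1cc(Oc2c(OC)cc(OC)c(Br)c2OC)c(OCc2ccccc2)c(Oc2c(OC)cc(OC)c(Br)c2OC)c1 | intermediate
8 | dimethyl malonate | COC(=O)CC(=O)OC | starting material
9 | 2-benzyloxy-5-methoxy-1,3-bis{3-[bis(methoxycarbonyl)methyl]-2,4,6-trimethoxyphenoxy}benzene (bis(arylmalonate), key-step precursor) | COc1cc(Oc2c(OC)cc(OC)c(C(C(=O)OC)C(=O)OC)c2OC)c(OCc2ccccc2)c(Oc2c(OC)cc(OC)c(C(C(=O)OC)C(=O)OC)c2OC)c1 | intermediate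
10 | dimethyl 3-oxopentanedioate | COC(=O)CC(=O)CC(=O)OC | starting material
11 | open-chain bis-Claisen adduct: as 9, with each CH(CO2Me)2 replaced by CH(CO2Me)C(O)CH(CO2Me)C(O)CH2CO2Me (drawn all-keto; the enolisable CH centres hold no fixed configuration; not isolated) | COc1cc(Oc2c(OC)cc(OC)c(C(C(=O)OC)C(=O)C(C(=O)OC)C(=O)CC(=O)OC)c2OC)c(OCc2ccccc2)c(Oc2c(OC)cc(OC)c(C(C(=O)OC)C(=O)C(C(=O)OC)C(=O)CC(=O)OC)c2OC)c1 | intermediate
12 | 2-benzyloxy-5-methoxy-1,3-bis{3-[2,4,6-trihydroxy-3,5-bis(methoxycarbonyl)phenyl]-2,4,6-trimethoxyphenoxy}benzene (key-step product) | COc1cc(Oc2c(OC)cc(OC)c(-c3c(O)c(C(=O)OC)c(O)c(C(=O)OC)c3O)c2OC)c(OCc2ccccc2)c(Oc2c(OC)cc(OC)c(-c3c(O)c(C(=O)OC)c(O)c(C(=O)OC)c3O)c2OC)c1 | intermediate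
13 | tetracarboxylic acid of 12 (not isolated) | COc1cc(Oc2c(OC)cc(OC)c(-c3c(O)c(C(=O)O)c(O)c(C(=O)O)c3O)c2OC)c(OCc2ccccc2)c(Oc2c(OC)cc(OC)c(-c3c(O)c(C(=O)O)c(O)c(C(=O)O)c3O)c2OC)c1 | intermediate
14 | 2-benzyloxy-5-methoxy-1,3-bis[2,4,6-trimethoxy-3-(2,4,6-trihydroxyphenyl)phenoxy]benzene | COc1cc(Oc2c(OC)cc(OC)c(-c3c(O)cc(O)cc3O)c2OC)c(OCc2ccccc2)c(Oc2c(OC)cc(OC)c(-c3c(O)cc(O)cc3O)c2OC)c1 | intermediate
15 | 2-benzyloxy-5-methoxy-1,3-bis[2,4,6-trimethoxy-3-(2,4,6-trimethoxyphenyl)phenoxy]benzene | COc1cc(Oc2c(OC)cc(OC)c(-c3c(OC)cc(OC)cc3OC)c2OC)c(OCc2ccccc2)c(Oc2c(OC)cc(OC)c(-c3c(OC)cc(OC)cc3OC)c2OC)c1 | intermediate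
16 | 4-methoxy-2,6-bis[2,4,6-trimethoxy-3-(2,4,6-trimethoxyphenyl)phenoxy]phenol | COc1cc(Oc2c(OC)cc(OC)c(-c3c(OC)cc(OC)cc3OC)c2OC)c(O)c(Oc2c(OC)cc(OC)c(-c3c(OC)cc(OC)cc3OC)c2OC)c1 | intermediate
17 | 4-fluoro-2,6-dimethoxybenzaldehyde | COc1cc(F)cc(OC)c1C=O | starting material
18 | 3-bromo-4-fluoro-2,6-dimethoxybenzaldehyde | COc1cc(F)c(Br)c(OC)c1C=O | intermediate
19 | (2,4,6-trimethoxyphenyl)boronic acid | COc1cc(OC)c(B(O)O)c(OC)c1 | starting material
20 | 4-fluoro-2,6-dimethoxy-3-(2,4,6-trimethoxyphenyl)benzaldehyde | COc1cc(F)c(-c2c(OC)cc(OC)cc2OC)c(OC)c1C=O | intermediate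
21 | 4-bromo-2,6-dimethoxyphenol | COc1cc(Br)cc(OC)c1O | starting material
22 | 4-(4-bromo-2,6-dimethoxyphenoxy)-2,6-dimethoxy-3-(2,4,6-trimethoxyphenyl)benzaldehyde | COc1cc(Oc2c(OC)cc(Br)cc2OC)c(-c2c(OC)cc(OC)cc2OC)c(OC)c1C=O | intermediate
23 | 4-(4-bromo-2,6-dimethoxyphenoxy)-2,6-dimethoxy-3-(2,4,6-trimethoxyphenyl)phenyl formate (not isolated) | COc1cc(Oc2c(OC)cc(Br)cc2OC)c(-c2c(OC)cc(OC)cc2OC)c(OC)c1OC=O | intermediate
24 | 4-(4-bromo-2,6-dimethoxyphenoxy)-2,6-dimethoxy-3-(2,4,6-trimethoxyphenyl)phenol | COc1cc(Oc2c(OC)cc(Br)cc2OC)c(-c2c(OC)cc(OC)cc2OC)c(OC)c1O | intermediate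
25 | (3,5-dimethoxyphenyl)boronic acid | COc1cc(OC)cc(B(O)O)c1 | starting material
26 | 1-(4-bromo-2,6-dimethoxyphenoxy)-4-(3,5-dimethoxyphenoxy)-3,5-dimethoxy-2-(2,4,6-trimethoxyphenyl)benzene (rings A, B, B', C) | COc1cc(OC)cc(Oc2c(OC)cc(Oc3c(OC)cc(Br)cc3OC)c(-c3c(OC)cc(OC)cc3OC)c2OC)c1 | intermediate
27 | docosa-O-methyl ether of the target (all 22 hydroxyls as OMe) | COc1cc(OC)cc(Oc2c(OC)cc(Oc3c(OC)cc(Oc4c(Oc5c(OC)cc(OC)c(-c6c(OC)cc(OC)cc6OC)c5OC)cc(OC)cc4Oc4c(OC)cc(OC)c(-c5c(OC)cc(OC)cc5OC)c4OC)cc3OC)c(-c3c(OC)cc(OC)cc3OC)c2OC)c1 | intermediate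
28 | CNP0117322.0 | Oc1cc(O)cc(Oc2c(O)cc(Oc3c(O)cc(Oc4c(Oc5c(O)cc(O)c(-c6c(O)cc(O)cc6O)c5O)cc(O)cc4Oc4c(O)cc(O)c(-c5c(O)cc(O)cc5O)c4O)cc3O)c(-c3c(O)cc(O)cc3O)c2O)c1 | target

## Step count and risks

Total step count: 16.
Longest linear sequence: 11 (steps 1 to 9, 15 and 16). Steps 10 to 14 form the side branch.

**Steps most likely to fail**

1. **Step 6.**
   - What may go wrong: the enolate of 10 may condense with itself faster than it acylates the crowded malonate esters. The malonate may rest as its unreactive enolate. Ring closure may stop at the oxygen-cyclised stage. Only one of the two arms may react.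
   - Fallback (known chemistry): it sets out from dibromide 7 and comes back at 15. A twofold Suzuki–Miyaura coupling of 7 with boronic acid 19 [Pd(OAc)2, SPhos, K3PO4, toluene–H2O, 100 °C] would install both rings F as their trimethyl ethers. It would give 15 directly, bypassing steps 5 to 8. Couplings to biaryls with four ortho substituents are established for this ligand class. This fallback makes no new compound (entry F0).

2. **Step 5.**
   - What may go wrong: insertion of palladium into electron-rich bromides flanked by two methoxy groups may be slow. The palladium malonate may rest as an O,O-chelate that does not eliminate reductively. Hydrodebromination may compete, and the second coupling may lag behind the first.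
   - Fallback: it sets out from 7 and comes back at 9. Bromine–lithium exchange on both rings E (n-BuLi, THF, −78 °C) is followed by polar addition to dimethyl 2-oxomalonate. Acetylation of the alkoxides in the same flask (Ac2O) would give the bis(acetoxymalonate) F1. Reductive removal of both α-acetoxy groups with SmI2 (THF–MeOH, −78 to 0 °C) would then give 9. The hindered C–C bonds are thus made by carbonyl addition instead of cross-coupling.

3. **Step 15.**
   - What may go wrong: the phenoxide oxygen of 16 lies between two bulky aryloxy groups. Its binding to copper and the C–O bond formation may be slow enough that hydrodebromination of 26 or oxidative decay of the phenol takes over.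
   - Fallback: it sets out from 26 and comes back at 27. Bromine–lithium exchange (n-BuLi, THF, −78 °C), B(OiPr)3 and aqueous acid would turn 26 into the ring C boronic acid F2. This is joined to 16 by a Chan–Lam coupling [Cu(OAc)2, pyridine, 4 Å MS, CH2Cl2, rt]. The polarity of ring C is reversed, and the union runs oxidatively at room temperature.

## Further compounds

F0 | step 6 | none | none
F1 | step 5 | 2-benzyloxy-5-methoxy-1,3-bis{3-[acetoxybis(methoxycarbonyl)methyl]-2,4,6-trimethoxyphenoxy}benzene | COc1cc(Oc2c(OC)cc(OC)c(C(OC(C)=O)(C(=O)OC)C(=O)OC)c2OC)c(OCc2ccccc2)c(Oc2c(OC)cc(OC)c(C(OC(C)=O)(C(=O)OC)C(=O)OC)c2OC)c1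
F2 | step 15 | {4-[4-(3,5-dimethoxyphenoxy)-3,5-dimethoxy-2-(2,4,6-trimethoxyphenyl)phenoxy]-3,5-dimethoxyphenyl}boronic acid | COc1cc(OC)cc(Oc2c(OC)cc(Oc3c(OC)cc(B(O)O)cc3OC)c(-c3c(OC)cc(OC)cc3OC)c2OC)c1
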